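All runs stem from a simulated flask with made-up constants, and the scatter is random.

I decided to follow the rate of making left-handed product and to write it as a product of factors, one per partner, each the fraction of its charge still there.

- elm: left-handed substrate 0.34 M; right-handed substrate 0.34 M; reagent 1.5 equiv; free catalyst 1 mol%; the very flask that is asked about, followed so far
- flask: left-handed substrate 0.34 M; reagent 1.50 equiv; free catalyst 1 mol%; right-handed substrate 0.34 M

- elm (time / h: left-handed product / %): 0.500: 1; 0.833: 6; 1.33: 9; 2.00: 13; 4.00: 22; 6.00: 25

(standard deviation of a reading: 1.5 percentage points)

- free catalyst is single-handed; left-handed substrate and right-handed substrate are mirror images of each other, charged as a racemate, each of them at the stated concentration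
- no earlier run changes the charge of free catalyst; that part of a forecast is a guess
- no earlier run changes the charge of reagent; that part of a forecast is a guess

- apparent order in free catalyst when 50% of the left-handed substrate and right-handed substrate together are converted (percent change of the rate of making left-handed product for one percent more free catalyst charged)
- apparent order in reagent when 50% of the left-handed substrate and right-handed substrate together are converted (percent change of the rate of making left-handed product for one percent more reagent charged)

The elm run is this flask followed so far. Its left-handed product came at 0.0800 /h of the pair charged between 0.500 h and 2.00 h, then at 0.0300 /h up to 6.00 h, a slowing by a factor of 2.67 as read. At 6.00 h the reading puts the left-handed substrate factor at 50.0% and the reagent factor at best at 66.7%.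

I supposed that each step takes one reagent, one free catalyst and one substrate. Dividing the rates of the two substrates then cancels reagent and catalyst, and integrating makes the left-handed fraction left equal the right-handed fraction left raised to the selectivity factor. So at fixed conversion the substrate factors ignore both charges, and my guess for free catalyst is first order. At 50% conversion the pair has used as much reagent as there was left-handed substrate, so the reagent factor stands at 33.3%. The used amount being fixed, the order in reagent is the reagent leverage, the charge divided by what is left of it at that conversion: 3.00.

The forecast gave 1 in free catalyst and 1 in reagent, holding that “extra charge raises the remaining reagent disproportionately, by about 1.5 times if 1 equiv remains”. On reagent my reckoning differs from it.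

The simulation gave 1.0 in free catalyst and 3.0 in reagent.

    reagent + free catalyst + left-handed substrate → free catalyst + left-handed product (k = 0.0250 /M²/s)
    reagent + free catalyst + right-handed substrate → free catalyst + right-handed product (k = 0.00419 /M²/s)
    free catalyst → spent catalyst (k = 2.53 × 10⁻⁸ /s)

In this flask at 4.02 h the step to left-handed product used reagent 3.9 times as fast as the step to right-handed product, yet both drew on one charge, and the order of 3.0 stands beside the leverage of 3.00. By 20.0 h, at 51.9% conversion and so a little past the point asked about, this flask held 31% of its reagent, a charge-to-remainder ratio of 3.23, with free catalyst still at 99.8%.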